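## Retrosynthetic overview
1. 18 comes from 17 by hydrolysis. 17 comes from the acyclic epoxide 13 in one cationic cascade. A C10–C11 bromiranium ion closes the bromocyclohexane ring first (C6–C11), then the methylenecyclohexane ring (C2–C7), and loss of Me3Si ends the cascade.
2. The bromiranium ion is not made from Br+ and a tetraene, because Br+ would attack the terminal alkene or the allylsilane. It is made from the internal epoxide by O→Br exchange with double inversion (Ph3PBr2, then HFIP).
3. 13 comes from 10 by Sharpless epoxidation steered by the C12-OH, tosylation, and prenyl cuprate coupling (C12–C13).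
4. 10 comes from 8, Me3SiCH2Cu and 4 in a three-component carbocupration/benzylation. This forms C3–CH2Si and C1–C2 and sets the Z-allylsilane.
5. 8 comes from (E)-geranylacetone 5. 4 comes from methyl 4-hydroxy-3-methylbenzoate 1.

Assumption: geranylacetone is bought as the pure E isomer. Locants C1–C16 in the text count the terpene chain from the benzylic carbon.

## Route

Step 1
Reactants: 1 methyl 4-hydroxy-3-methylbenzoate
Product: 2 methyl 3-bromo-4-hydroxy-5-methylbenzoate
Conditions: Br2 (1.05 equiv), AcOH, rt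
Reagents that add atoms: bromine, BrBr
Why: Electrophilic aromatic bromination goes to the only free position ortho to the phenol, since the para position carries the ester.

Step 2
Reactants: 2 methyl 3-bromo-4-hydroxy-5-methylbenzoate
Product: 3 methyl 3-bromo-4-(tert-butyldimethylsilyloxy)-5-methylbenzoate
Conditions: TBSCl, imidazole, DMF, rt to 40 °C
Reagents that add atoms: tert-butyldimethylsilyl chloride, CC(C)(C)[Si](C)(C)Cl
Why: Imidazole-promoted silyl ether formation masks the phenol so that it cannot quench the organometallics or later capture the C3 cation as a chroman.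

Step 3
Reactants: 3 methyl 3-bromo-4-(tert-butyldimethylsilyloxy)-5-methylbenzoate
Product: 4 methyl 3-bromo-5-(bromomethyl)-4-(tert-butyldimethylsilyloxy)benzoate
Conditions: NBS, AIBN (cat.), PhCF3, reflux
Reagents that add atoms: N-bromosuccinimide, O=C1CCC(=O)N1Br
Why: In this Wohl–Ziegler bromination the ring methyl holds the only benzylic C–H bonds, and the electron-poor ring is not brominated further.

Step 4
Reactants: 5 (E)-geranylacetone
Product: 7 (5E)-6,10-dimethylundeca-5,9-dien-1-yne, via enol phosphate 6 (not isolated)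
Conditions: LDA, THF, −78 °C; ClP(O)(OEt)2, −78 °C to rt; then LDA (2.3 equiv), −78 °C to rt; H2O
Reagents that add atoms: none
Why: This Negishi-type methyl ketone to alkyne conversion runs by kinetic enolisation at CH3, O-phosphorylation and E2 loss of diethyl phosphate, and it leaves the E-alkene untouched.

Step 5
Reactants: 7 (5E)-6,10-dimethylundeca-5,9-dien-1-yne
Product: 8 (2E,6E)-2,6-dimethylundeca-2,6-dien-10-yn-1-ol
Conditions: SeO2 (10 mol %), t-BuOOH, salicylic acid (10 mol %), CH2Cl2, 0 °C to rt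
Reagents that add atoms: tert-butyl hydroperoxide, CC(C)(C)OO
Why: Catalytic SeO2 allylic oxidation (ene reaction then [2,3]-shift) prefers the terminal isopropylidene group and gives only the E-CH2OH.

Step 6
Reactants: 8 (2E,6E)-2,6-dimethylundeca-2,6-dien-10-yn-1-ol; 4 methyl 3-bromo-5-(bromomethyl)-4-(tert-butyldimethylsilyloxy)benzoate
Product: 10 methyl 3-bromo-4-(tert-butyldimethylsilyloxy)-5-[(2Z,6E,10E)-12-hydroxy-7,11-dimethyl-3-(trimethylsilylmethyl)dodeca-2,6,10-trien-1-yl]benzoate, via alkenylcopper 9 (not isolated)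
Conditions: Me3SiCH2MgCl (2.3 equiv), CuBr·SMe2 (1.3 equiv), Et2O–Me2S, −40 to 0 °C; then 4, DMPU, −30 °C to rt; aq NH4Cl
Reagents that add atoms: (trimethylsilyl)methylmagnesium chloride, C[Si](C)(C)C[Mg]Cl
Why: In this Normant carbocupration Me3SiCH2–Cu adds syn to the 1-alkyne with Cu on the terminal carbon, and the benzylic bromide alkylates the alkenylcopper with retention, so ArCH2 and CH2SiMe3 end up cis (2Z).

Step 7
Reactants: 10 methyl 3-bromo-4-(tert-butyldimethylsilyloxy)-5-[(2Z,6E,10E)-12-hydroxy-7,11-dimethyl-3-(trimethylsilylmethyl)dodeca-2,6,10-trien-1-yl]benzoate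
Product: 12 methyl 3-bromo-4-(tert-butyldimethylsilyloxy)-5-[(2Z,6E,10S,11S)-10,11-epoxy-7,11-dimethyl-12-(tosyloxy)-3-(trimethylsilylmethyl)dodeca-2,6-dien-1-yl]benzoate, via epoxy alcohol 11 (not isolated)
Conditions: Ti(OiPr)4 (10 mol %), L-(+)-DET (12 mol %), t-BuOOH, 4 Å MS, CH2Cl2, −20 °C; P(OMe)3; then TsCl, Et3N, DMAP (cat.), −20 to 0 °C
Reagents that add atoms: tert-butyl hydroperoxide, CC(C)(C)OO; p-toluenesulfonyl chloride, Cc1ccc(cc1)S(=O)(=O)Cl
Why: In this Katsuki–Sharpless epoxidation with in situ derivatisation only the allylic-alcohol alkene binds to titanium, and L-(+)-tartrate delivers oxygen to the face that gives 10S,11S (this alkene class typically gives at least 94% ee).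

Step 8
Reactants: 12 methyl 3-bromo-4-(tert-butyldimethylsilyloxy)-5-[(2Z,6E,10S,11S)-10,11-epoxy-7,11-dimethyl-12-(tosyloxy)-3-(trimethylsilylmethyl)dodeca-2,6-dien-1-yl]benzoate
Product: 13 methyl 3-bromo-4-(tert-butyldimethylsilyloxy)-5-[(2Z,6E,10S,11S)-10,11-epoxy-7,11,15-trimethyl-3-(trimethylsilylmethyl)hexadeca-2,6,14-trien-1-yl]benzoate
Conditions: prenylMgCl (4 equiv), CuI (2 equiv), THF–Me2S, −78 to −30 °C; aq NH4Cl
Reagents that add atoms: 3-methylbut-2-enylmagnesium chloride, CC(C)=CC[Mg]Cl
Why: A Gilman-type allylic cuprate displaces the 2,3-epoxy tosylate by SN2 and bonds through its primary α-carbon, while the ester, ArBr, the trisubstituted epoxide and both stereocentres stay untouched at low temperature.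

Step 9
Reactants: 13 methyl 3-bromo-4-(tert-butyldimethylsilyloxy)-5-[(2Z,6E,10S,11S)-10,11-epoxy-7,11,15-trimethyl-3-(trimethylsilylmethyl)hexadeca-2,6,14-trien-1-yl]benzoate
Product: 17 methyl 3-bromo-5-{[(1R,4aS,5R,6R,8aS)-6-bromo-5,8a-dimethyl-2-methylidene-5-(4-methylpent-3-enyl)decahydronaphthalen-1-yl]methyl}-4-(tert-butyldimethylsilyloxy)benzoate, via alkoxyphosphonium bromide 14 (not isolated), via vicinal dibromide 15 (not isolated), via bromiranium ion 16 (not isolated)
Conditions: Ph3PBr2 (1.0 equiv), 2,6-di-tert-butyl-4-methylpyridine, CH2Cl2, −78 to −20 °C; then cannulate into (CF3)2CHOH (5 mM), 0 °C to rt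
Reagents that add atoms: dibromotriphenylphosphorane, BrP(Br)(c1ccccc1)(c1ccccc1)c1ccccc1
Why: Proposed new method: [Ph3PBr]+Br− phosphonylates the epoxide oxygen and bromide opens it anti to give 14, whose tertiary C11–OPPh3+ leaves with backside participation of the C10 bromine (the other opening regioisomer collapses to the same ion), so the (10S,11S)-epoxide becomes the opposite-face bromiranium ion 16 with inversion at both carbons, stored as dibromide 15 until HFIP re-ionises the tertiary C–Br; because no free Br+ is present the prenyl alkene and the allylsilane are spared, 16 is opened at C11 by the E-C6=C7 alkene and the C7 cation by the Z-allylsilane through a chair–chair Stork–Eschenmoser array that fixes C10 R (equatorial Br), C11 R, C6 S, C7 S and C2 R, and bromide removes Me3Si from the β-silyl cation to give only the exocyclic alkene; the closest known reaction types are the Ph3PX2 conversion of epoxides into vicinal dihalides and the enantiospecific HFIP solvolysis of vicinal bromochlorides or bromohydrin esters in bromonium polyene cyclisations.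

Step 10
Reactants: 17 methyl 3-bromo-5-{[(1R,4aS,5R,6R,8aS)-6-bromo-5,8a-dimethyl-2-methylidene-5-(4-methylpent-3-enyl)decahydronaphthalen-1-yl]methyl}-4-(tert-butyldimethylsilyloxy)benzoate
Product: 18 callophycoic acid H
Conditions: LiOH, THF–MeOH–H2O, 45 °C; then 1 M HCl
Reagents that add atoms: lithium hydroxide, [Li+].[OH-]
Why: Saponification and hydroxide cleavage of the electron-poor aryl silyl ether happen in one pot, and the equatorial neopentyl-type bromide survives because it has no anti-periplanar hydrogen and is shielded from SN2.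

## Compound list
1 | methyl 4-hydroxy-3-methylbenzoate | COC(=O)c1ccc(O)c(C)c1 | starting material
2 | methyl 3-bromo-4-hydroxy-5-methylbenzoate | COC(=O)c1cc(C)c(O)c(Br)c1 | intermediate
3 | methyl 3-bromo-4-(tert-butyldimethylsilyloxy)-5-methylbenzoate | COC(=O)c1cc(C)c(O[Si](C)(C)C(C)(C)C)c(Br)c1 | intermediate
4 | methyl 3-bromo-5-(bromomethyl)-4-(tert-butyldimethylsilyloxy)benzoate | COC(=O)c1cc(CBr)c(O[Si](C)(C)C(C)(C)C)c(Br)c1 | intermediate
5 | (E)-geranylacetone, (5E)-6,10-dimethylundeca-5,9-dien-2-one | CC(=O)CC/C=C(\C)CCC=C(C)C | starting material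
6 | diethyl (5E)-6,10-dimethylundeca-1,5,9-trien-2-yl phosphate (not isolated) | C=C(OP(=O)(OCC)OCC)CC/C=C(\C)CCC=C(C)C | intermediate
7 | (5E)-6,10-dimethylundeca-5,9-dien-1-yne | C#CCC/C=C(\C)CCC=C(C)C | intermediate
8 | (2E,6E)-2,6-dimethylundeca-2,6-dien-10-yn-1-ol | C#CCC/C=C(\C)CC/C=C(\C)CO | intermediate
9 | alkenylcopper(I) from syn addition of Me3SiCH2Cu to the chloromagnesium alkoxide of 8, Cu on the terminal carbon cis to CH2SiMe3 (not isolated) | [Cu]/C=C(\C[Si](C)(C)C)CC/C=C(\C)CC/C=C(\C)CO[Mg]Cl | intermediate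
10 | (2Z,6E,10E)-allylsilane allylic alcohol (name in step 6) | COC(=O)c1cc(C/C=C(\C[Si](C)(C)C)CC/C=C(\C)CC/C=C(\C)CO)c(O[Si](C)(C)C(C)(C)C)c(Br)c1 | intermediate
11 | (10S,11S)-10,11-epoxy-12-ol derived from 10 (not isolated) | COC(=O)c1cc(C/C=C(\C[Si](C)(C)C)CC/C=C(\C)CC[C@@H]2O[C@@]2(C)CO)c(O[Si](C)(C)C(C)(C)C)c(Br)c1 | intermediate
12 | (10S,11S)-epoxy tosylate (name in step 7) | COC(=O)c1cc(C/C=C(\C[Si](C)(C)C)CC/C=C(\C)CC[C@@H]2O[C@@]2(C)COS(=O)(=O)c2ccc(C)cc2)c(O[Si](C)(C)C(C)(C)C)c(Br)c1 | intermediate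
13 | (2Z,6E,10S,11S)-epoxy trienyl allylsilane (name in step 8) | COC(=O)c1cc(C/C=C(\C[Si](C)(C)C)CC/C=C(\C)CC[C@@H]2O[C@@]2(C)CCC=C(C)C)c(O[Si](C)(C)C(C)(C)C)c(Br)c1 | intermediate
14 | (10R,11S)-10-bromo-11-(triphenylphosphoniooxy) bromide from 13 (not isolated) | COC(=O)c1cc(C/C=C(\C[Si](C)(C)C)CC/C=C(\C)CC[C@@H](Br)[C@@](C)(O[P+](c2ccccc2)(c2ccccc2)c2ccccc2)CCC=C(C)C)c(O[Si](C)(C)C(C)(C)C)c(Br)c1.[Br-] | intermediate
15 | (10R,11S)-10,11-dibromide (not isolated) | COC(=O)c1cc(C/C=C(\C[Si](C)(C)C)CC/C=C(\C)CC[C@@H](Br)[C@@](C)(Br)CCC=C(C)C)c(O[Si](C)(C)C(C)(C)C)c(Br)c1 | intermediate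
16 | C10–C11 bromiranium bromide, Br on the face opposite the former epoxide oxygen (not isolated) | COC(=O)c1cc(C/C=C(\C[Si](C)(C)C)CC/C=C(\C)CC[C@H]2[Br+][C@]2(C)CCC=C(C)C)c(O[Si](C)(C)C(C)(C)C)c(Br)c1.[Br-] | intermediate
17 | callophycoic acid H methyl ester O-TBS ether (name in step 9) | C=C1CC[C@@H]2[C@@](C)(CCC=C(C)C)[C@H](Br)CC[C@@]2(C)[C@@H]1Cc1cc(C(=O)OC)cc(Br)c1O[Si](C)(C)C(C)(C)C | intermediate
18 | callophycoic acid H, 3-bromo-5-{[(1R,4aS,5R,6R,8aS)-6-bromo-5,8a-dimethyl-2-methylidene-5-(4-methylpent-3-enyl)decahydronaphthalen-1-yl]methyl}-4-hydroxybenzoic acid | C=C1CC[C@@H]2[C@@](C)(CCC=C(C)C)[C@H](Br)CC[C@@]2(C)[C@@H]1Cc1cc(C(=O)O)cc(Br)c1O | target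

## Step count and risks

Total step count: 10.

Longest linear sequence: 8 steps (steps 1, 2, 3, 6, 7, 8, 9 and 10).

**Step 9 (highest risk).**
- What can go wrong:
  - The phosphonium-activated epoxide could be attacked by the C6=C7 alkene before bromide arrives.
  - 14 could eliminate instead of ionising with bromine participation.
  - Bromide could capture 16 at C10, which would erode the ee.
- Fallback: it sets out from 13 and comes back at 17.
  - Open the epoxide with the soft bromide source Li2NiBr4 in THF. This is an SN2 attack at the secondary carbon C10 and gives the (10R,11S)-bromohydrin F1.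
  - Acylate the tertiary hydroxyl group with trifluoroacetic anhydride and pyridine to give the bromo trifluoroacetate F2, and purify it.
  - Ionise F2 in buffered HFIP. The cascade then starts from an isolated, defined bromiranium precursor of the bromohydrin-ester type.

**Step 6.**
- What can go wrong:
  - Me3SiCH2Cu is a sluggish carbocupration partner.
  - The hindered benzylic bromide may alkylate 9 slowly.
- Fallback: it sets out from 8 and 4 and comes back at 10.
  - Quench the alkenylcopper 9 with iodine to give the (Z)-alkenyl iodide F3.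
  - Separately, convert 4 with zinc dust and LiCl into the benzylic zinc bromide F4.
  - Join the two by Pd-catalysed Negishi coupling at room temperature. The alkenyl iodide reacts well before the aryl bromide, and the alkene geometry is kept.

**Step 8.**
- What can go wrong:
  - The prenyl ligand could bond through its γ-carbon.
  - The cuprate could touch the epoxide or the ester.
- Fallback: it sets out from 12 and comes back at 17.
  - Use the degenerate allyl cuprate, which cannot give regioisomers, to make the but-3-enyl epoxide F5.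
  - Run the step 9 cascade on F5 to give the but-3-enyl bicycle F6. The terminal vinyl group is inert in that step.
  - Build the trisubstituted alkene last by ruthenium-catalysed cross metathesis of F6 with 2-methylbut-2-ene. The hindered exocyclic methylene does not take part.

## Further compounds
F1 | step 9 | methyl 3-bromo-5-[(2Z,6E,10R,11S)-10-bromo-11-hydroxy-7,11,15-trimethyl-3-(trimethylsilylmethyl)hexadeca-2,6,14-trien-1-yl]-4-(tert-butyldimethylsilyloxy)benzoate | COC(=O)c1cc(C/C=C(\C[Si](C)(C)C)CC/C=C(\C)CC[C@@H](Br)[C@@](C)(O)CCC=C(C)C)c(O[Si](C)(C)C(C)(C)C)c(Br)c1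
F2 | step 9 | 11-O-trifluoroacetate of F1 (10R,11S) | COC(=O)c1cc(C/C=C(\C[Si](C)(C)C)CC/C=C(\C)CC[C@@H](Br)[C@@](C)(OC(=O)C(F)(F)F)CCC=C(C)C)c(O[Si](C)(C)C(C)(C)C)c(Br)c1
F3 | step 6 | (2E,6E,10Z)-11-iodo-2,6-dimethyl-10-(trimethylsilylmethyl)undeca-2,6,10-trien-1-ol | I/C=C(\C[Si](C)(C)C)CC/C=C(\C)CC/C=C(\C)CO
F4 | step 6 | [3-bromo-2-(tert-butyldimethylsilyloxy)-5-(methoxycarbonyl)benzyl]zinc bromide | COC(=O)c1cc(C[Zn]Br)c(O[Si](C)(C)C(C)(C)C)c(Br)c1
F5 | step 8 | methyl 3-bromo-4-(tert-butyldimethylsilyloxy)-5-[(2Z,6E,10S,11S)-10,11-epoxy-7,11-dimethyl-3-(trimethylsilylmethyl)pentadeca-2,6,14-trien-1-yl]benzoate | COC(=O)c1cc(C/C=C(\C[Si](C)(C)C)CC/C=C(\C)CC[C@@H]2O[C@@]2(C)CCC=C)c(O[Si](C)(C)C(C)(C)C)c(Br)c1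
F6 | step 8 | analogue of 17 with a but-3-enyl group in place of the 4-methylpent-3-enyl group | C=C1CC[C@@H]2[C@@](C)(CCC=C)[C@H](Br)CC[C@@]2(C)[C@@H]1Cc1cc(C(=O)OC)cc(Br)c1O[Si](C)(C)C(C)(C)C
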